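Microphyllinic acid is cut at the depside ester into two resorcylate halves that carry the same C6 2-oxoheptyl arm. Everything rests on making ring A by a [4+2] benzannulation: a 1,1,3-trioxygenated butadiene delivers C2 to C5 with the C2 hydroxyl and C4 methoxyl, and a benzyl but-2-ynoate delivers C1 with its carboxyl and C6 with the side chain, whose ketone is masked as a dioxolane on the ynoate C4 substituent. One operation thus forms the C1–C2 and C5–C6 bonds, closes and aromatizes ring A and fixes its 1,2,4,6 pattern. The same ynoate and a bis-silyloxy diene give ring B; esterification, deketalization and hydrogenolysis finish.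

Key step: step 6

Assumption: the enol ether and ketene acetal geometry of 8, 13 and 14 is immaterial because these carbons become aromatic, so their SMILES carry no double-bond descriptors. The transient cycloadducts 9 and 15 are racemic at their single ketal carbon, which is lost on aromatization. The target has no stereocenter. The given structures were checked and needed no correction. The ynoate is kept as designed (dioxolane, benzyl ester) and also serves as the dienophile for ring B.

Step 1
Reactants: 1 ethyl 3-oxooctanoate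
Product: 2 ethyl 2-(2-pentyl-1,3-dioxolan-2-yl)acetate
Conditions: HOCH2CH2OH (3 equiv), p-TsOH·H2O (cat.), toluene, reflux, Dean–Stark
Reagents that add atoms: ethylene glycol, OCCO
Why: Acid-catalysed ketalization with azeotropic removal of water is standard for β-keto esters and masks the ketone before any hydride or carbanion chemistry.

Step 2
Reactants: 2 ethyl 2-(2-pentyl-1,3-dioxolan-2-yl)acetate
Product: 3 2-(2-pentyl-1,3-dioxolan-2-yl)acetaldehyde
Conditions: i-Bu2AlH (1.1 equiv), CH2Cl2, −78 °C; aq. KNaC4H4O6 work-up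
Reagents that add atoms: none
Why: Partial ester reduction should stop at the aluminium hemiacetal, which is stabilized at −78 °C by chelation to a dioxolane oxygen and releases the aldehyde only on work-up.

Step 3
Reactants: 3 2-(2-pentyl-1,3-dioxolan-2-yl)acetaldehyde
Product: 4 2-pentyl-2-(prop-2-yn-1-yl)-1,3-dioxolane
Conditions: dimethyl (1-diazo-2-oxopropyl)phosphonate, K2CO3, MeOH, 0 °C to rt
Reagents that add atoms: dimethyl (1-diazo-2-oxopropyl)phosphonate, CC(=O)C(=[N+]=[N-])P(=O)(OC)OC
Why: The Ohira–Bestmann variant of the Seyferth–Gilbert homologation turns the enolizable aldehyde into the terminal alkyne under carbonate conditions mild enough to leave the β-ketal in place.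

Step 4
Reactants: 4 2-pentyl-2-(prop-2-yn-1-yl)-1,3-dioxolane; 5 benzyl chloroformate
Product: 6 benzyl 4-(2-pentyl-1,3-dioxolan-2-yl)but-2-ynoate
Conditions: n-BuLi, THF, −78 °C; then cannulate into ClCO2Bn, THF, −78 to −20 °C
Reagents that add atoms: none
Why: C-acylation of a lithium acetylide by a chloroformate is the standard alkynoate synthesis, and inverse addition at low temperature keeps base away from the acidic propargylic CH2 of the product.

Step 5
Reactants: 7 methyl (E)-3-methoxybut-2-enoate
Product: 8 1,3-dimethoxy-1-(trimethylsilyloxy)buta-1,3-diene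
Conditions: LiN(i-Pr)2, THF, −78 °C; Me3SiCl, −78 °C to rt; distil under reduced pressure
Reagents that add atoms: chlorotrimethylsilane, C[Si](C)(C)Cl
Why: γ-Deprotonation of the vinylogous ester gives the dienolate, and O-silylation traps it as the silyl ketene acetal diene (a standard vinylketene acetal preparation).

Step 6
Reactants: 6 benzyl 4-(2-pentyl-1,3-dioxolan-2-yl)but-2-ynoate; 8 1,3-dimethoxy-1-(trimethylsilyloxy)buta-1,3-diene
Product: 11 benzyl 2-hydroxy-4-methoxy-6-[(2-pentyl-1,3-dioxolan-2-yl)methyl]benzoate, via cyclohexadiene cycloadduct 9 (not isolated), via aryl trimethylsilyl ether 10 (not isolated)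
Conditions: 8 (3 equiv), toluene, 120 °C, sealed tube; then sat. aq. NH4Cl/THF, rt
Reagents that add atoms: none
Why: The electron-rich diene 8 and the electron-poor ynoate 6 combine in a concerted but strongly asynchronous [4+2] cycloaddition in which the unsubstituted CH2 terminus of 8 bonds to the β-carbon of 6 (C5–C6 of ring A) and the ketene acetal carbon to the α-carbon (C1–C2), giving 1,4-cyclohexadiene 9. Loss of methanol from the mixed methyl silyl ketal of 9 across the ring (1,4-elimination, thermal or on the mildly acidic work-up) aromatizes it to 10, and hydrolysis of the labile aryl O–Si bond leaves the C2 phenol hydrogen-bonded to the ester. The closest known reaction type is the Diels–Alder benzannulation of 1-alkoxy-1-silyloxy-3-alkoxybutadienes with alkynoates and allenoates to give resorcylates. Ring A is closed as a six-membered carbocycle by intermolecular cycloaddition, both ring bonds being made in the same step, and no stereocenter remains because the only sp3 ketal carbon of 9 is flattened on aromatization. The one selectivity needed is regiochemical, and it is secured by the matched polarization of the partners: the two oxygen donors of 8 make its CH2 terminus the nucleophilic end and the ester makes the β-carbon of 6 the electrophilic end, which places the hydroxyl ortho and the methoxyl para to the carboxyl. The dioxolane keeps the 5-oxo-2-ynoate from isomerizing to an allenyl ketone or cyclizing to a pyranone, and the benzyl ester allows a neutral release of the acid afterwards.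

Step 7
Reactants: 11 benzyl 2-hydroxy-4-methoxy-6-[(2-pentyl-1,3-dioxolan-2-yl)methyl]benzoate
Product: 12 2-hydroxy-4-methoxy-6-[(2-pentyl-1,3-dioxolan-2-yl)methyl]benzoic acid
Conditions: H2 (1 atm), Pd/C (10 wt %), EtOAc, rt
Reagents that add atoms: none
Why: Hydrogenolysis of the benzyl ester over palladium on carbon is neutral, so the dioxolane, the aryl methyl ether and the phenol should be untouched.

Step 8
Reactants: 13 methyl 3-(trimethylsilyloxy)but-2-enoate
Product: 14 1-methoxy-1,3-bis(trimethylsilyloxy)buta-1,3-diene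
Conditions: LiN(i-Pr)2, THF, −78 °C; Me3SiCl, −78 °C to rt; distil under reduced pressure
Reagents that add atoms: chlorotrimethylsilane, C[Si](C)(C)Cl
Why: γ-Deprotonation of the silyl enol ether ester and O-silylation of the dienolate is the standard preparation of this bis-silyloxy diene, a masked acetoacetate dianion.

Step 9
Reactants: 6 benzyl 4-(2-pentyl-1,3-dioxolan-2-yl)but-2-ynoate; 14 1-methoxy-1,3-bis(trimethylsilyloxy)buta-1,3-diene
Product: 17 benzyl 2,4-dihydroxy-6-[(2-pentyl-1,3-dioxolan-2-yl)methyl]benzoate, via cyclohexadiene cycloadduct 15 (not isolated), via bis(trimethylsilyl) ether 16 (not isolated)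
Conditions: 14 (3 equiv), toluene, 120 °C, sealed tube; then sat. aq. NH4Cl/THF, rt
Reagents that add atoms: none
Why: The same Diels–Alder benzannulation as in step 6, with the same regiochemical bias, should give the ring B resorcylate after loss of methanol and hydrolysis of both aryl silyl ethers.

Step 10
Reactants: 12 2-hydroxy-4-methoxy-6-[(2-pentyl-1,3-dioxolan-2-yl)methyl]benzoic acid; 17 benzyl 2,4-dihydroxy-6-[(2-pentyl-1,3-dioxolan-2-yl)methyl]benzoate
Product: 18 benzyl 2-hydroxy-4-({2-hydroxy-4-methoxy-6-[(2-pentyl-1,3-dioxolan-2-yl)methyl]benzoyl}oxy)-6-[(2-pentyl-1,3-dioxolan-2-yl)methyl]benzoate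
Conditions: DCC (1.1 equiv), DMAP (cat.), CH2Cl2, 0 °C to rt
Reagents that add atoms: none
Why: Carbodiimide (Steglich-type) esterification under neutral conditions should acylate the C4 hydroxyl of 17, the only phenol not tied up in a hydrogen bond to an ortho carbonyl, as is usual in depside couplings of chelated hydroxy acids.

Step 11
Reactants: 18 benzyl 2-hydroxy-4-({2-hydroxy-4-methoxy-6-[(2-pentyl-1,3-dioxolan-2-yl)methyl]benzoyl}oxy)-6-[(2-pentyl-1,3-dioxolan-2-yl)methyl]benzoate
Product: 19 benzyl 2-hydroxy-4-{[2-hydroxy-4-methoxy-6-(2-oxoheptyl)benzoyl]oxy}-6-(2-oxoheptyl)benzoate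
Conditions: 2 M aq. HCl, THF, rt
Reagents that add atoms: water, O
Why: Acid-catalysed hydrolysis frees both dialkyl ketones from their dioxolanes, while the aryl and benzyl esters are stable to dilute aqueous acid at room temperature, and doing it before the acid is freed avoids lactonization onto the new ketone.

Step 12
Reactants: 19 benzyl 2-hydroxy-4-{[2-hydroxy-4-methoxy-6-(2-oxoheptyl)benzoyl]oxy}-6-(2-oxoheptyl)benzoate
Product: 20 microphyllinic acid, 2-hydroxy-4-{[2-hydroxy-4-methoxy-6-(2-oxoheptyl)benzoyl]oxy}-6-(2-oxoheptyl)benzoic acid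
Conditions: H2 (1 atm), Pd/C (10 wt %), EtOAc, rt
Reagents that add atoms: none
Why: Neutral hydrogenolysis of the benzyl ester should leave the depside ester, the non-benzylic dialkyl ketones and the methyl ether intact, so the target is released without acid or base.

Compound list
1 | ethyl 3-oxooctanoate | CCCCCC(=O)CC(=O)OCC | starting material
2 | ethyl 2-(2-pentyl-1,3-dioxolan-2-yl)acetate | CCCCCC1(CC(=O)OCC)OCCO1 | intermediate
3 | 2-(2-pentyl-1,3-dioxolan-2-yl)acetaldehyde | CCCCCC1(CC=O)OCCO1 | intermediate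
4 | 2-pentyl-2-(prop-2-yn-1-yl)-1,3-dioxolane | CCCCCC1(CC#C)OCCO1 | intermediate
5 | benzyl chloroformate | O=C(Cl)OCc1ccccc1 | starting material
6 | benzyl 4-(2-pentyl-1,3-dioxolan-2-yl)but-2-ynoate | CCCCCC1(CC#CC(=O)OCc2ccccc2)OCCO1 | intermediate
7 | methyl (E)-3-methoxybut-2-enoate | CO/C(C)=C/C(=O)OC | starting material
8 | 1,3-dimethoxy-1-(trimethylsilyloxy)buta-1,3-diene | COC(=C)C=C(OC)O[Si](C)(C)C | intermediate
9 | benzyl 4,6-dimethoxy-2-[(2-pentyl-1,3-dioxolan-2-yl)methyl]-6-(trimethylsilyloxy)cyclohexa-1,4-diene-1-carboxylate (racemic, not isolated) | CCCCCC1(CC2=C(C(=O)OCc3ccccc3)C(OC)(O[Si](C)(C)C)C=C(OC)C2)OCCO1 | intermediate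
10 | benzyl 4-methoxy-2-[(2-pentyl-1,3-dioxolan-2-yl)methyl]-6-(trimethylsilyloxy)benzoate (not isolated) | CCCCCC1(Cc2cc(OC)cc(O[Si](C)(C)C)c2C(=O)OCc2ccccc2)OCCO1 | intermediate
11 | benzyl 2-hydroxy-4-methoxy-6-[(2-pentyl-1,3-dioxolan-2-yl)methyl]benzoate | CCCCCC1(Cc2cc(OC)cc(O)c2C(=O)OCc2ccccc2)OCCO1 | intermediate
12 | 2-hydroxy-4-methoxy-6-[(2-pentyl-1,3-dioxolan-2-yl)methyl]benzoic acid | CCCCCC1(Cc2cc(OC)cc(O)c2C(=O)O)OCCO1 | intermediate
13 | methyl 3-(trimethylsilyloxy)but-2-enoate (commercial; either geometry or the mixture) | COC(=O)C=C(C)O[Si](C)(C)C | starting material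
14 | 1-methoxy-1,3-bis(trimethylsilyloxy)buta-1,3-diene | COC(=CC(=C)O[Si](C)(C)C)O[Si](C)(C)C | intermediate
15 | benzyl 6-methoxy-2-[(2-pentyl-1,3-dioxolan-2-yl)methyl]-4,6-bis(trimethylsilyloxy)cyclohexa-1,4-diene-1-carboxylate (racemic, not isolated) | CCCCCC1(CC2=C(C(=O)OCc3ccccc3)C(OC)(O[Si](C)(C)C)C=C(O[Si](C)(C)C)C2)OCCO1 | intermediate
16 | benzyl 2-[(2-pentyl-1,3-dioxolan-2-yl)methyl]-4,6-bis(trimethylsilyloxy)benzoate (not isolated) | CCCCCC1(Cc2cc(O[Si](C)(C)C)cc(O[Si](C)(C)C)c2C(=O)OCc2ccccc2)OCCO1 | intermediate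
17 | benzyl 2,4-dihydroxy-6-[(2-pentyl-1,3-dioxolan-2-yl)methyl]benzoate | CCCCCC1(Cc2cc(O)cc(O)c2C(=O)OCc2ccccc2)OCCO1 | intermediate
18 | benzyl 2-hydroxy-4-({2-hydroxy-4-methoxy-6-[(2-pentyl-1,3-dioxolan-2-yl)methyl]benzoyl}oxy)-6-[(2-pentyl-1,3-dioxolan-2-yl)methyl]benzoate | CCCCCC1(Cc2cc(OC(=O)c3c(O)cc(OC)cc3CC4(CCCCC)OCCO4)cc(O)c2C(=O)OCc5ccccc5)OCCO1 | intermediate
19 | benzyl 2-hydroxy-4-{[2-hydroxy-4-methoxy-6-(2-oxoheptyl)benzoyl]oxy}-6-(2-oxoheptyl)benzoate | CCCCCC(=O)Cc1cc(OC(=O)c2c(O)cc(OC)cc2CC(=O)CCCCC)cc(O)c1C(=O)OCc1ccccc1 | intermediate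
20 | microphyllinic acid, 2-hydroxy-4-{[2-hydroxy-4-methoxy-6-(2-oxoheptyl)benzoyl]oxy}-6-(2-oxoheptyl)benzoic acid | CCCCCC(=O)Cc1cc(OC(=O)c2c(O)cc(OC)cc2CC(=O)CCCCC)cc(O)c1C(=O)O | target

Total step count: 12. Longest linear sequence: 9 steps (steps 1, 2, 3, 4, 6, 7, 10, 11, 12).

Steps most likely to fail

Step 6. The β-alkylated ynoate may add more slowly than the diene is consumed by hydrolysis or thermal decomposition, or the adduct may aromatize by losing silanol instead of methanol and so keep a C2 methyl ether. Fallback: the methoxyl is installed after ring formation instead of being carried by the diene. It sets out from resorcylate 17 and comes back to the route at 11. Treating 17 with MeI (1.05 equiv) and K2CO3 in acetone at rt should methylate only the C4 hydroxyl, since the C2 hydroxyl is held in a hydrogen bond to the ester, and gives 11 directly. Because 17 has a cycloaddition-free access of its own (fallback to step 9), this path needs no Diels–Alder reaction at all. It makes no compound outside the list (F0).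

Step 9. The same slow cycloaddition may be made worse by the greater lability of the bis-silyl diene, which can lose or transfer a silyl group before it reacts. Fallback: ring B is built by a polyketide-type aldol aromatization instead of a cycloaddition. It sets out from ester 2 and comes back to the route at 17. Ester 2 with MeNH(OMe)·HCl and i-PrMgCl in THF at −20 °C should give N-methoxy-N-methyl-2-(2-pentyl-1,3-dioxolan-2-yl)acetamide F1. Commercial 2,2,6-trimethyl-4H-1,3-dioxin-4-one is C-acetylated (LiN(SiMe3)2, THF, −78 °C; AcCl) to 2,2-dimethyl-6-(2-oxopropyl)-4H-1,3-dioxin-4-one F2. The dianion of F2 (LiN(i-Pr)2, 2 equiv, THF, −78 °C) is acylated at its terminal carbon by F1 to give 2,2-dimethyl-6-[2,4-dioxo-5-(2-pentyl-1,3-dioxolan-2-yl)pentyl]-4H-1,3-dioxin-4-one F3. Heating F3 with benzyl alcohol in toluene at 110 °C expels acetone, and the acylketene is trapped as benzyl 3,5,7-trioxo-8-(2-pentyl-1,3-dioxolan-2-yl)octanoate F4. Cs2CO3 in CH2Cl2/i-PrOH followed by AcOH should close F4 by intramolecular aldol condensation between C2 and the C7 ketone and dehydrate it to 17.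

Step 10. Attack of the phenol on the doubly ortho-substituted activated acid may be slow enough that rearrangement to the N-acylurea or self-esterification through the free C2 phenol of 12 competes. Fallback: the C2 hydroxyl is masked and the acid is activated as its chloride under neutral conditions. It sets out from acid 12 and comes back to the route at 18. Acid 12 with t-BuMe2SiCl and imidazole in DMF should give tert-butyldimethylsilyl 2-[(tert-butyldimethylsilyl)oxy]-4-methoxy-6-[(2-pentyl-1,3-dioxolan-2-yl)methyl]benzoate F5. Oxalyl chloride with catalytic DMF in CH2Cl2 at 0 °C converts the silyl ester directly, without free HCl, into 2-[(tert-butyldimethylsilyl)oxy]-4-methoxy-6-[(2-pentyl-1,3-dioxolan-2-yl)methyl]benzoyl chloride F6. F6 with 17, Et3N and catalytic DMAP in CH2Cl2 acylates the C4 hydroxyl to give benzyl 4-({2-[(tert-butyldimethylsilyl)oxy]-4-methoxy-6-[(2-pentyl-1,3-dioxolan-2-yl)methyl]benzoyl}oxy)-2-hydroxy-6-[(2-pentyl-1,3-dioxolan-2-yl)methyl]benzoate F7. Bu4NF buffered with AcOH in THF at 0 °C removes the aryl silyl ether and gives 18.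

Further compounds
F0 | step 6 | none | none
F1 | step 9 | N-methoxy-N-methyl-2-(2-pentyl-1,3-dioxolan-2-yl)acetamide | CCCCCC1(CC(=O)N(C)OC)OCCO1
F2 | step 9 | 2,2-dimethyl-6-(2-oxopropyl)-4H-1,3-dioxin-4-one | CC(=O)CC1=CC(=O)OC(C)(C)O1
F3 | step 9 | 2,2-dimethyl-6-[2,4-dioxo-5-(2-pentyl-1,3-dioxolan-2-yl)pentyl]-4H-1,3-dioxin-4-one | CCCCCC1(CC(=O)CC(=O)CC2=CC(=O)OC(C)(C)O2)OCCO1
F4 | step 9 | benzyl 3,5,7-trioxo-8-(2-pentyl-1,3-dioxolan-2-yl)octanoate | CCCCCC1(CC(=O)CC(=O)CC(=O)CC(=O)OCc2ccccc2)OCCO1
F5 | step 10 | tert-butyldimethylsilyl 2-[(tert-butyldimethylsilyl)oxy]-4-methoxy-6-[(2-pentyl-1,3-dioxolan-2-yl)methyl]benzoate | CCCCCC1(Cc2cc(OC)cc(O[Si](C)(C)C(C)(C)C)c2C(=O)O[Si](C)(C)C(C)(C)C)OCCO1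
F6 | step 10 | 2-[(tert-butyldimethylsilyl)oxy]-4-methoxy-6-[(2-pentyl-1,3-dioxolan-2-yl)methyl]benzoyl chloride | CCCCCC1(Cc2cc(OC)cc(O[Si](C)(C)C(C)(C)C)c2C(Cl)=O)OCCO1
F7 | step 10 | benzyl 4-({2-[(tert-butyldimethylsilyl)oxy]-4-methoxy-6-[(2-pentyl-1,3-dioxolan-2-yl)methyl]benzoyl}oxy)-2-hydroxy-6-[(2-pentyl-1,3-dioxolan-2-yl)methyl]benzoate | CCCCCC1(Cc2cc(OC(=O)c3c(O[Si](C)(C)C(C)(C)C)cc(OC)cc3CC4(CCCCC)OCCO4)cc(O)c2C(=O)OCc5ccccc5)OCCO1
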